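**Retrosynthetic overview**
- The C13' methyl ketone of the target is carried as a terminal alkene, so the last disconnection is a Tsuji–Wacker oxidation of (S)-5,7-dimethoxy-3-(tetradec-13-enyl)phthalide.
- The phthalide is cut at C3–C3a and C7a–C1 into pentadec-14-enyl N,N-diisopropylcarbamate and 3,5-dimethoxybenzyne, the latter released from lithiated 1-fluoro-3,5-dimethoxybenzene.
- Structural feature used: C3a and C7a are neighbouring ring carbons, C7a sits beside the C7 methoxy group, and the C3–O2–C1 unit is already the C–O–C(=O) backbone of an alkyl carbamate. A 3-methoxy-type aryne can therefore take up C3 at C3a and then C1 at C7a.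
- The carbamate comes from pentadec-14-en-1-ol and N,N-diisopropylcarbamoyl chloride, and the alkenol from 12-bromododecan-1-ol and allylmagnesium bromide.
- Ring order: the benzene ring is bought; the lactone ring, the only ring formed, and the C3 stereocentre are made together in the aryne step.

Key step: step 3

Remark on the chemistry: n-BuLi is assumed to lithiate 1-fluoro-3,5-dimethoxybenzene between fluorine and a methoxy group, the usual site for fluoroanisoles; any lithiation between the two methoxy groups cannot lose LiF and returns the arene on work-up. (+)-Sparteine is taken as a commercial reagent.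

**Step 1**
Reactants: 1 12-bromododecan-1-ol; 2 allylmagnesium bromide
Product: 3 pentadec-14-en-1-ol
Conditions: 2 (2.5 equiv), Li2CuCl4 (3 mol %), THF, −10 °C to rt; aq. NH4Cl
Reagents that add atoms: allylmagnesium bromide (2), C=CC[Mg]Br
Why: Copper-catalysed sp3–sp3 coupling of a primary alkyl bromide with a Grignard reagent (Kochi-type coupling); the first equivalent of 2 only deprotonates the hydroxyl group and the magnesium alkoxide is a spectator.

**Step 2**
Reactants: 3 pentadec-14-en-1-ol; 4 N,N-diisopropylcarbamoyl chloride
Product: 5 pentadec-14-enyl N,N-diisopropylcarbamate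
Conditions: NaH, THF, 0 °C; then 4, reflux
Reagents that add atoms: N,N-diisopropylcarbamoyl chloride (4), CC(C)N(C(C)C)C(=O)Cl
Why: O-Carbamoylation of the sodium alkoxide with the carbamoyl chloride, the standard preparation of Hoppe carbamates; the remote alkene is inert.

**Step 3**
Reactants: 5 pentadec-14-enyl N,N-diisopropylcarbamate (1.5 equiv); 6 1-fluoro-3,5-dimethoxybenzene (1.0 equiv)
Product: 12 (S)-5,7-dimethoxy-3-(tetradec-13-enyl)phthalide, via lithiocarbamate 7 (not isolated), via fluoroaryllithium 8 (not isolated), via 3,5-dimethoxybenzyne 9 (not isolated), via aryllithium adduct 10 (not isolated), via hydroxy amide 11 (not isolated)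
Conditions: 5, s-BuLi (1.4 equiv), (+)-sparteine (1.5 equiv), Et2O, −78 °C, 5 h; separate flask: 6, n-BuLi (1.0 equiv), THF, −78 °C, 1 h; cold aryllithium solution cannulated over 2 h into the lithiocarbamate held at −50 °C, then to rt; then 3 M aq. HCl, dioxane, 70 °C
Reagents that add atoms: none
Why: Proposed new method: s-BuLi/(+)-sparteine removes the pro-R hydrogen at C1 of 5 (Hoppe deprotonation) to give the configurationally stable (R)-lithiocarbamate 7, while aryllithium 8 loses LiF to give aryne 9, whose C7 methoxy group polarises the strained bond so that 7 enters at the distal carbon (future C3a) and lithium ends up on C7a next to that methoxy group, as in known organolithium additions to 3-methoxyarynes. The addition is a four-centre syn carbolithiation and should proceed with retention at carbon, as do nearly all electrophilic substitutions of non-benzylic lithiated carbamates, so the sparteine-defined (R)-centre of 7 becomes (S)-C3, the only new stereocentre. Aryllithium 10 then attacks the carbamate carbonyl five atoms away (5-exo-trig, forming C7a–C1) and the tetrahedral intermediate expels the alkoxide, an anionic 1,4 O-to-C carbamoyl shift analogous to the known rearrangement of ortho-lithiated benzyl carbamates, giving 11 as its lithium alkoxide. Aqueous acid then recloses O2–C1 by 5-exo-trig attack of the hydroxyl group on the protonated amide with loss of diisopropylamine, the usual lactonisation of ortho-(hydroxyalkyl)benzamides to phthalides, and because both methoxy groups are meta to C3 an ionisation that would racemise this centre is not favoured. The closest known reactions are sparteine-mediated lithiation–substitution of alkyl carbamates and three-component couplings of organometallics with methoxyarynes from lithiated fluoroarenes; new is the use of a chiral α-oxy organolithium as the aryne acceptor partner with its own carbamate as the internal electrophile. The step needs cross-selectivity (7 and not 8 adding to 9), secured by slow addition of 8 to an excess of 7, and it needs 7 to survive at the temperature at which LiF is lost, which is why the hold temperature should first be fixed by a furan-trapping calibration of 8.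

**Step 4**
Reactants: 12 (S)-5,7-dimethoxy-3-(tetradec-13-enyl)phthalide
Product: 13 CJ-13,108, (S)-5,7-dimethoxy-3-(13-oxotetradecyl)phthalide
Conditions: PdCl2 (10 mol %), CuCl (1 equiv), O2 (1 atm), DMF/H2O 7:1, rt
Reagents that add atoms: water, O
Why: Tsuji–Wacker oxidation, in which PdCl2 (divalent palladium) activates the terminal alkene for Markovnikov attack of water, β-hydride elimination and tautomerisation give the methyl ketone, and CuCl/O2 reoxidise the zerovalent palladium; the lactone, the aryl ethers and the remote C3 stereocentre are not touched.

**Compound list**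
1 | 12-bromododecan-1-ol | OCCCCCCCCCCCCBr | starting material
2 | allylmagnesium bromide | C=CC[Mg]Br | starting material
3 | pentadec-14-en-1-ol | OCCCCCCCCCCCCCC=C | intermediate
4 | N,N-diisopropylcarbamoyl chloride | CC(C)N(C(C)C)C(=O)Cl | starting material
5 | pentadec-14-enyl N,N-diisopropylcarbamate | CC(C)N(C(C)C)C(=O)OCCCCCCCCCCCCCC=C | intermediate
6 | 1-fluoro-3,5-dimethoxybenzene | COc1cc(F)cc(OC)c1 | starting material
7 | [(1R)-1-(N,N-diisopropylcarbamoyloxy)pentadec-14-enyl]lithium, as its (+)-sparteine complex | [Li][C@H](CCCCCCCCCCCCC=C)OC(=O)N(C(C)C)C(C)C | intermediate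
8 | (2-fluoro-4,6-dimethoxyphenyl)lithium | COc1cc(OC)c([Li])c(F)c1 | intermediate
9 | 3,5-dimethoxybenzyne (1,2-didehydro-3,5-dimethoxybenzene) | COC1=CC(OC)=CC#C1 | intermediate
10 | [2-[(1S)-1-(N,N-diisopropylcarbamoyloxy)pentadec-14-enyl]-4,6-dimethoxyphenyl]lithium | COc1cc(OC)c([Li])c(c1)[C@H](CCCCCCCCCCCCC=C)OC(=O)N(C(C)C)C(C)C | intermediate
11 | 2-[(1S)-1-hydroxypentadec-14-enyl]-4,6-dimethoxy-N,N-diisopropylbenzamide (present as its lithium alkoxide until the acid is added) | COc1cc(OC)c(C(=O)N(C(C)C)C(C)C)c(c1)[C@H](CCCCCCCCCCCCC=C)O | intermediate
12 | (S)-5,7-dimethoxy-3-(tetradec-13-enyl)phthalide | COc1cc(OC)c2c(c1)[C@H](CCCCCCCCCCCCC=C)OC2=O | intermediate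
13 | CJ-13,108, (S)-5,7-dimethoxy-3-(13-oxotetradecyl)phthalide | COc1cc(OC)c2c(c1)[C@H](CCCCCCCCCCCCC(C)=O)OC2=O | target

**Step count and risks**
Total step count: 4. Longest linear sequence: 4 steps (1 → 3 → 5 → 12 → 13).

Steps most likely to fail:

1. Step 3 (proposed new method). Three processes may defeat it: the lithiocarbamate may decompose or lose configuration before LiF is lost from the fluoroaryllithium, the fluoroaryllithium may add to the aryne itself, and proton transfer between the organolithiums may compete. The fallback uses known chemistry, sets out from 5 and returns at 12. Carbamate 5 is lithiated as before (s-BuLi, (+)-sparteine, Et2O, −78 °C) and treated with commercial 2-(3,5-dimethoxyphenyl)-4,4,5,5-tetramethyl-1,3,2-dioxaborolane. Boron enters with retention, and on warming (MgBr2·OEt2 if needed) the aryl group migrates with inversion, which should give (S)-2-[1-(3,5-dimethoxyphenyl)pentadec-14-enyl]-4,4,5,5-tetramethyl-1,3,2-dioxaborolane F1. Oxidation with NaOH/H2O2, with retention, should give (S)-1-(3,5-dimethoxyphenyl)pentadec-14-en-1-ol F2. NBS in MeCN at 0 °C should brominate the ring ortho to the carbinol and para to a methoxy group, giving (S)-1-(2-bromo-3,5-dimethoxyphenyl)pentadec-14-en-1-ol F3. Treatment with n-BuLi (2.2 equiv, THF, −78 °C), then CO2, then aqueous HCl should give 2-[(1S)-1-hydroxypentadec-14-enyl]-4,6-dimethoxybenzoic acid F4, which lactonises on acidification to 12.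

2. Step 4. Palladium hydride species may move the double bond along the chain before oxidation, which would give regioisomeric ketones that are hard to separate. The fallback sets out from 12 and returns at 13. Mukaiyama hydration (Co(acac)2, PhSiH3, O2, THF, rt) should give the Markovnikov alcohol (3S)-3-(13-hydroxytetradecyl)-5,7-dimethoxyphthalide F5 as a mixture of carbinol epimers. Oxidation with Dess–Martin periodinane in CH2Cl2 removes the extra stereocentre and should give 13.

3. Step 1. Homocoupling of the allyl Grignard reagent and reduction of the bromide, with the poorly soluble magnesium alkoxide slowing the substitution, may leave the coupling incomplete. The fallback sets out from 1 and returns at 3, replacing the polar coupling by a radical one. A Finkelstein exchange (NaI, acetone, reflux) should give 12-iodododecan-1-ol F6. Keck allylation (allyltributylstannane, AIBN, toluene, 80 °C), which tolerates the free hydroxyl group, should then give 3.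

**Further compounds**
F1 | step 3 | (S)-2-[1-(3,5-dimethoxyphenyl)pentadec-14-enyl]-4,4,5,5-tetramethyl-1,3,2-dioxaborolane | COc1cc(OC)cc(c1)[C@H](CCCCCCCCCCCCC=C)B1OC(C)(C)C(C)(C)O1
F2 | step 3 | (S)-1-(3,5-dimethoxyphenyl)pentadec-14-en-1-ol | COc1cc(OC)cc(c1)[C@H](CCCCCCCCCCCCC=C)O
F3 | step 3 | (S)-1-(2-bromo-3,5-dimethoxyphenyl)pentadec-14-en-1-ol | COc1cc(OC)c(Br)c(c1)[C@H](CCCCCCCCCCCCC=C)O
F4 | step 3 | 2-[(1S)-1-hydroxypentadec-14-enyl]-4,6-dimethoxybenzoic acid | COc1cc(OC)c(C(=O)O)c(c1)[C@H](CCCCCCCCCCCCC=C)O
F5 | step 4 | (3S)-3-(13-hydroxytetradecyl)-5,7-dimethoxyphthalide, mixture of carbinol epimers | COc1cc(OC)c2c(c1)[C@H](CCCCCCCCCCCCC(C)O)OC2=O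
F6 | step 1 | 12-iodododecan-1-ol | OCCCCCCCCCCCCI
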